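Ring A is made last, on a finished pyranone. Its six carbons C4a–C5–C6–C7–C8–C8a carry oxygen at C5, C7 and C8a and methyl at C6 and C8, the alternating pattern of a folded propionate chain, so the C5–C6 bond is disconnected as a Claisen condensation. In one base-mediated operation the propionyl CH2 (C6) is joined to an ester carbon (C5) held on ring C, methoxide leaves and the new ring aromatises to the 5,7-dihydroxy-6,8-dimethyl pattern. The precursor is a 6-aryl-4-pyranone (rings B and C complete) bearing CO2Me at C3 and a 3-oxopentan-2-yl chain at C2, assembled from an arylpropiolic acid, methyl 3-oxopentanoate and a propionyl Weinreb amide.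

Key step: step 6

Remark: ring atoms are named in flavone numbering (O1, C2 to C8a) also in the precursors; pyranone locants appear only inside compound names.
Assumption: compounds 1, 6 and 10 are purchased.

Step 1
Reactants: 1 3-hydroxy-4,5-dimethoxybenzaldehyde
Product: 2 3-(benzyloxy)-4,5-dimethoxybenzaldehyde
Conditions: BnBr (1.1 equiv), K2CO3 (1.5 equiv), DMF, rt
Reagents that add atoms: benzyl bromide, BrCc1ccccc1
Why: Williamson ether synthesis on the only acidic OH; the benzyl ether should survive n-BuLi, amide bases and the acylation chemistry and is removable at the end by hydrogenolysis.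

Step 2
Reactants: 2 3-(benzyloxy)-4,5-dimethoxybenzaldehyde
Product: 3 1-(benzyloxy)-5-(2,2-dibromoethenyl)-2,3-dimethoxybenzene
Conditions: CBr4 (2 equiv), PPh3 (4 equiv), CH2Cl2, 0 °C
Reagents that add atoms: carbon tetrabromide, BrC(Br)(Br)Br
Why: First stage of the Corey–Fuchs homologation, in which the ylide Ph3P=CBr2 formed from CBr4 and PPh3 should olefinate the electron-rich aryl aldehyde in a Wittig reaction while the ethers are spectators.

Step 3
Reactants: 3 1-(benzyloxy)-5-(2,2-dibromoethenyl)-2,3-dimethoxybenzene
Product: 5 3-[3-(benzyloxy)-4,5-dimethoxyphenyl]prop-2-ynoic acid, via lithium arylacetylide 4 (not isolated)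
Conditions: n-BuLi (2.2 equiv), THF, −78 °C; then CO2, −78 °C to rt; 1 M HCl
Reagents that add atoms: carbon dioxide, O=C=O
Why: Second stage of the Corey–Fuchs sequence, in which bromine–lithium exchange, α-elimination with 1,2-shift (Fritsch–Buttenberg–Wiechell rearrangement) and deprotonation by the second equivalent should give acetylide 4, which CO2 carboxylates; the aryl ethers are inert to n-BuLi at −78 °C.

Step 4
Reactants: 5 3-[3-(benzyloxy)-4,5-dimethoxyphenyl]prop-2-ynoic acid; 6 methyl 3-oxopentanoate
Product: 9 methyl 6-[3-(benzyloxy)-4,5-dimethoxyphenyl]-2-ethyl-4-oxo-4H-pyran-3-carboxylate, via arylpropioloyl chloride 7 (not isolated), via C-acylated keto ester 8 (not isolated)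
Conditions: (COCl)2 (1.2 equiv), cat. DMF, CH2Cl2, 0 °C to rt, evaporate; then 6 (1.1 equiv), MgCl2 (1.1 equiv), pyridine (2.5 equiv), CH2Cl2, 0 °C to rt; wash with 1 M HCl, then DMAP (0.1 equiv), CH2Cl2, rt
Reagents that add atoms: none
Why: Oxalyl chloride with catalytic DMF should give the ynoyl chloride without HCl addition across the triple bond, the magnesium chelate of the β-keto ester (soft enolisation) steers acylation to carbon, and the enolised triacylmethane 8 should close by 6-endo-dig oxa-Michael addition of the propionyl enol oxygen to the aryl-bearing ynone carbon (the classical γ-pyranone synthesis from ynoyl chlorides and β-keto esters); the ketone oxygen is a better nucleophile than the ester oxygen, so the ester ends at C3 and the ethyl group at C2 of the pyranone.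

Step 5
Reactants: 9 methyl 6-[3-(benzyloxy)-4,5-dimethoxyphenyl]-2-ethyl-4-oxo-4H-pyran-3-carboxylate; 10 N-methoxy-N-methylpropanamide
Product: 13 methyl 6-[3-(benzyloxy)-4,5-dimethoxyphenyl]-4-oxo-2-(3-oxopentan-2-yl)-4H-pyran-3-carboxylate (racemic), via lithium dienolate 11 (not isolated), via tetrahedral lithium adduct 12 (not isolated)
Conditions: LiN(SiMe3)2 (1.2 equiv), THF, −78 °C; then 10 (1.5 equiv), −78 to −20 °C; AcOH, −78 °C
Reagents that add atoms: none
Why: Lateral (vinylogous) enolate acylation in the manner of the Weinreb ketone synthesis: the CH2 of the 2-ethyl group is the only acidic C–H (conjugated through the ring double bond with both the ring ketone and the ester), dienolate 11 can regain the pyranone only by reacting at its exocyclic carbon, and the chelated adduct 12 should persist until the cold acidic quench, so that neither a second acylation nor proton transfer from the more acidic product occurs; the new stereocentre (future C8) forms as a racemate and is erased in step 6.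

Step 6
Reactants: 13 methyl 6-[3-(benzyloxy)-4,5-dimethoxyphenyl]-4-oxo-2-(3-oxopentan-2-yl)-4H-pyran-3-carboxylate (racemic)
Product: 16 2-[3-(benzyloxy)-4,5-dimethoxyphenyl]-5,7-dihydroxy-6,8-dimethyl-4H-chromen-4-one, via dilithium dianion 14 (not isolated), via chromenetrione tautomer 15 (not isolated)
Conditions: LiN(i-Pr)2 (3.0 equiv), THF, −78 °C to rt; then 1 M HCl
Reagents that add atoms: none
Why: Two equivalents of LiN(i-Pr)2 should remove first the doubly activated methine proton (future C8–H) and then a proton of the propionyl CH2 (future C6) to give dianion 14, whose terminal carbanion adds to the ester carbonyl on the neighbouring ring carbon; methoxide is expelled to give trione 15 as its enolate, and LiOMe or the third equivalent of amide removes C6–H so that the ring aromatises to the 5,7-bis(phenoxide), which is protonated on work-up. The reaction is an intramolecular Claisen (Dieckmann-type) condensation with aromatisation, closest to the base-mediated cyclisation of 2-(2-oxoalkyl)benzoates to naphthalene-1,3-diols and of 3,5,7-triketo esters to acylphloroglucinols, here carried over to a 4-pyranone-3-carboxylate. The carbocycle C4a–C5–C6–C7–C8–C8a is closed at C5–C6 in a 6-(enolendo)-exo-trig mode, nucleophile and ester being held cis on the C8a=C4a bond of ring C. No stereocentre survives, since the centre of 13 and the transient ones of 15 vanish on aromatisation. The step needs C- over O-acylation and must spare ring C: dianion formation makes C6 the most nucleophilic site, attack on the C4 carbonyl would demand a bridged bicycle with a bridgehead double bond, the hindered amide does not add to the pyranone, and only the C-acylated product is drained irreversibly by aromatisation, any enol lactone formed through the C7 oxygen being reopened by LiOMe.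

Step 7
Reactants: 16 2-[3-(benzyloxy)-4,5-dimethoxyphenyl]-5,7-dihydroxy-6,8-dimethyl-4H-chromen-4-one
Product: 17 5,7-dihydroxy-2-(3-hydroxy-4,5-dimethoxyphenyl)-6,8-dimethyl-4H-chromen-4-one (5,7,3'-trihydroxy-4',5'-dimethoxy-6,8-dimethylflavone)
Conditions: H2 (1 atm), Pd/C (10 wt%), THF/MeOH, rt
Reagents that add atoms: none
Why: Hydrogenolysis of the aryl benzyl ether over palladium on carbon should be much faster than reduction of the conjugated, 5-OH-chelated C2=C3 bond of ring C, so the reaction is followed and stopped at complete debenzylation.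

Compound list
1 | 3-hydroxy-4,5-dimethoxybenzaldehyde | COc1cc(C=O)cc(O)c1OC | starting material
2 | 3-(benzyloxy)-4,5-dimethoxybenzaldehyde | COc1cc(C=O)cc(OCc2ccccc2)c1OC | intermediate
3 | 1-(benzyloxy)-5-(2,2-dibromoethenyl)-2,3-dimethoxybenzene | COc1cc(C=C(Br)Br)cc(OCc2ccccc2)c1OC | intermediate
4 | lithium [3-(benzyloxy)-4,5-dimethoxyphenyl]acetylide | [Li]C#Cc1cc(OC)c(OC)c(OCc2ccccc2)c1 | intermediate (not isolated)
5 | 3-[3-(benzyloxy)-4,5-dimethoxyphenyl]prop-2-ynoic acid | COc1cc(C#CC(=O)O)cc(OCc2ccccc2)c1OC | intermediate
6 | methyl 3-oxopentanoate | CCC(=O)CC(=O)OC | starting material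
7 | 3-[3-(benzyloxy)-4,5-dimethoxyphenyl]prop-2-ynoyl chloride | COc1cc(C#CC(=O)Cl)cc(OCc2ccccc2)c1OC | intermediate (not isolated)
8 | methyl 2-{3-[3-(benzyloxy)-4,5-dimethoxyphenyl]prop-2-ynoyl}-3-oxopentanoate (keto form drawn; enolised, no defined configuration) | CCC(=O)C(C(=O)OC)C(=O)C#Cc1cc(OC)c(OC)c(OCc2ccccc2)c1 | intermediate (not isolated)
9 | methyl 6-[3-(benzyloxy)-4,5-dimethoxyphenyl]-2-ethyl-4-oxo-4H-pyran-3-carboxylate | CCc1oc(-c2cc(OC)c(OC)c(OCc3ccccc3)c2)cc(=O)c1C(=O)OC | intermediate
10 | N-methoxy-N-methylpropanamide | CCC(=O)N(C)OC | starting material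
11 | lithium dienolate of 9, methyl 6-[3-(benzyloxy)-4,5-dimethoxyphenyl]-2-ethylidene-4-(lithiooxy)-2H-pyran-3-carboxylate (alkene geometry not defined) | CC=C1OC(-c2cc(OC)c(OC)c(OCc3ccccc3)c2)=CC(O[Li])=C1C(=O)OC | intermediate (not isolated)
12 | tetrahedral lithium adduct of 11 and 10 (mixture of diastereomers) | CCC(O[Li])(N(C)OC)C(C)c1oc(-c2cc(OC)c(OC)c(OCc3ccccc3)c2)cc(=O)c1C(=O)OC | intermediate (not isolated)
13 | methyl 6-[3-(benzyloxy)-4,5-dimethoxyphenyl]-4-oxo-2-(3-oxopentan-2-yl)-4H-pyran-3-carboxylate (racemic) | CCC(=O)C(C)c1oc(-c2cc(OC)c(OC)c(OCc3ccccc3)c2)cc(=O)c1C(=O)OC | intermediate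
14 | dilithium dianion of 13 (C8 and C6 deprotonated; alkene geometries not defined) | CC=C(O[Li])C(C)=C1OC(-c2cc(OC)c(OC)c(OCc3ccccc3)c2)=CC(O[Li])=C1C(=O)OC | intermediate (not isolated)
15 | 2-[3-(benzyloxy)-4,5-dimethoxyphenyl]-6,8-dimethyl-4H-chromene-4,5,7(6H,8H)-trione (keto tautomer of 16, present as its lithium enolate; configuration not defined) | CC1C(=O)C(C)c2oc(-c3cc(OC)c(OC)c(OCc4ccccc4)c3)cc(=O)c2C1=O | intermediate (not isolated)
16 | 2-[3-(benzyloxy)-4,5-dimethoxyphenyl]-5,7-dihydroxy-6,8-dimethyl-4H-chromen-4-one | COc1cc(-c2cc(=O)c3c(O)c(C)c(O)c(C)c3o2)cc(OCc4ccccc4)c1OC | intermediate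
17 | 5,7-dihydroxy-2-(3-hydroxy-4,5-dimethoxyphenyl)-6,8-dimethyl-4H-chromen-4-one | COc1cc(-c2cc(=O)c3c(O)c(C)c(O)c(C)c3o2)cc(O)c1OC | target

Total step count: 7. Longest linear sequence: 7 steps (1 to 17).

Steps most likely to fail

1. Step 6. Ring closure may be diverted by several processes:
- acylation through the C7 enolate oxygen in place of C6;
- incomplete second deprotonation;
- a dianion whose partial double-bond character at C8–C8a holds C6 away from the ester;
- base-induced opening of ring C.

Fallback: ring A would be brought in ready-made by the chalcone route, setting out from aldehyde 2. Commercial 2',4',6'-trihydroxyacetophenone is C-methylated twice (MeI, NaOMe, MeOH) to the symmetrical 2',4',6'-trihydroxy-3',5'-dimethylacetophenone F1. This is protected with MOMCl and i-Pr2NEt as 2'-hydroxy-4',6'-bis(methoxymethoxy)-3',5'-dimethylacetophenone F2. Claisen–Schmidt condensation of F2 with 2 (KOH, EtOH) should give the (E)-2'-hydroxychalcone F3. Oxidative cyclisation with catalytic I2 in DMSO at 120 °C gives the 5,7-bis(methoxymethoxy)flavone F4; because F1 is symmetrical, no 6/8 regiochemical question arises. HCl in MeOH then removes the acetals and returns the route at 16, before step 7.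

2. Step 5. The stabilised, cross-conjugated dienolate may be too weak a nucleophile for the Weinreb amide, the adduct alkoxide may close onto the neighbouring ester, or the amide base may attack the ester.

Fallback: the same C7–C8 bond would be made without strong base, setting out from 9. Treatment with t-BuMe2SiOTf and Et3N in CH2Cl2 gives the silyl dienol ether methyl 6-[3-(benzyloxy)-4,5-dimethoxyphenyl]-4-[(tert-butyldimethylsilyl)oxy]-2-ethylidene-2H-pyran-3-carboxylate F5. This is acylated at its exocyclic carbon with propionyl chloride and ZnCl2 in CH2Cl2 (Mukaiyama-type acylation), which restores the pyranone and returns the route at 13.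

3. Step 4. The magnesium enolate may be acylated on oxygen, the triacylmethane may lose an acyl group during work-up, HCl or pyridine may add across the ynoyl triple bond, or closure may proceed through the wrong oxygen.

Fallback: the keto ester would be used as its enamine, setting out from 6 and from chloride 7 (made from 5 as in step 4). Condensation of 6 with pyrrolidine (toluene, removal of water) gives methyl (E)-3-(pyrrolidin-1-yl)pent-2-enoate F6. C-Acylation of F6 with 7 (Et3N, CH2Cl2, 0 °C) gives the push–pull enaminone methyl 2-{3-[3-(benzyloxy)-4,5-dimethoxyphenyl]prop-2-ynoyl}-3-(pyrrolidin-1-yl)pent-2-enoate F7. Aqueous HCl in THF hydrolyses the enamine, and the freed enol closes onto the ynone, returning the route at 9.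

Further compounds
F1 | step 6 | 2',4',6'-trihydroxy-3',5'-dimethylacetophenone | CC(=O)c1c(O)c(C)c(O)c(C)c1O
F2 | step 6 | 2'-hydroxy-4',6'-bis(methoxymethoxy)-3',5'-dimethylacetophenone | CC(=O)c1c(O)c(C)c(OCOC)c(C)c1OCOC
F3 | step 6 | (E)-3-[3-(benzyloxy)-4,5-dimethoxyphenyl]-1-[2-hydroxy-4,6-bis(methoxymethoxy)-3,5-dimethylphenyl]prop-2-en-1-one | COCOc1c(C)c(O)c(C(=O)/C=C/c2cc(OC)c(OC)c(OCc3ccccc3)c2)c(OCOC)c1C
F4 | step 6 | 2-[3-(benzyloxy)-4,5-dimethoxyphenyl]-5,7-bis(methoxymethoxy)-6,8-dimethyl-4H-chromen-4-one | COCOc1c(C)c(OCOC)c2c(=O)cc(-c3cc(OC)c(OC)c(OCc4ccccc4)c3)oc2c1C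
F5 | step 5 | methyl 6-[3-(benzyloxy)-4,5-dimethoxyphenyl]-4-[(tert-butyldimethylsilyl)oxy]-2-ethylidene-2H-pyran-3-carboxylate (alkene geometry not defined) | CC=C1OC(-c2cc(OC)c(OC)c(OCc3ccccc3)c2)=CC(O[Si](C)(C)C(C)(C)C)=C1C(=O)OC
F6 | step 4 | methyl (E)-3-(pyrrolidin-1-yl)pent-2-enoate | CC/C(N1CCCC1)=C\C(=O)OC
F7 | step 4 | methyl 2-{3-[3-(benzyloxy)-4,5-dimethoxyphenyl]prop-2-ynoyl}-3-(pyrrolidin-1-yl)pent-2-enoate (push–pull alkene, geometry not defined) | CCC(N1CCCC1)=C(C(=O)OC)C(=O)C#Cc1cc(OC)c(OC)c(OCc2ccccc2)c1
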